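The runs come from a simulation on assumed constants; scatter was added.

Compare at equal conversion.

- Thursday's: Z 1.5 M; L 1.5 equiv; X 2 mol%; run made earlier
- flask: Z 1.5 M; L 1.50 equiv; X 1 mol%

- Thursday's (time / min: D / %, Z / %): 3.00: 8, 95; 6.00: 4, 92; 10.0: 11, 90; 15.0: 15, 79; 20.0: 26, 78; 25.0: 31, 71

(scatter of a reading: 2 percentage points)

- the earlier runs were read with a standard deviation of 2 percentage points
- on the list of suspects stand: L + X -> G; Z + G -> Q; Q -> X + D; L -> E
- no earlier run changes the charge of X; that part of a forecast is a guess

- apparent order in X when 50% of the Z are converted (percent change of the rate of making D for one percent more X charged)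

1. I carry one measure: the turnover rate, D made per hour per X charged (the turnover frequency), 37.2 h⁻¹. I read it from Thursday's last D, at 25.0 min, so it is an average up to then and carries that reading's scatter.

2. I turn the question round. An order of 0 needs this flask, with 1 mol% X, to keep Thursday's rate of making D. Each X must then turn over twice as fast, at 74.4 h⁻¹.

3. On the suspect list, D comes from Q, a form of X. Both charges start at 1.5 M Z, so equal conversion means equal Z used. But L → E, if it is real, runs on the clock without X. In this flask, with less X, I expect the same conversion to come later and [L] to stand lower.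

4. So I expect an order a little above 1, not one falling towards 0. At order 1, carrying Thursday's straight line on, I estimate 50% conversion in this flask after 1.34 h.

5. The forecast gives 1.03, “pushing the order slightly above 1”.

6. The flask gives 1.2.

    L + X → G (k = 0.0110 L mol⁻¹ s⁻¹)
    Z + G → Q (k = 0.0230 L mol⁻¹ s⁻¹)
    Q → X + D (k = 0.0390 s⁻¹)
    L → E (k = 3.90 × 10⁻⁵ s⁻¹)

7. This flask reaches 50% conversion at 1.70 h, later than my 1.34 h. There it makes D at 0.326 M h⁻¹, which is 21.7 h⁻¹ per X charged, 0.584 of the turnover rate read on Thursday.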